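**Retrosynthetic overview**
1. Locants: each half is numbered as a 1-aryl-1,2-dihydronaphthalene (C1 aryl, C2/C3 carboxyl, C4 vinylic CH, C5 biaryl carbon, C6/C7 oxygen). Ring A is the unprimed carbocycle (1R,2S) and ring B the primed one (1'S,2'R). O-demethylation, ester hydrolysis and imide hydrolysis lead back to bis-imide 16.
2. Key disconnection: in both carbocycles the benzhydrylic carbon C1 (C1') is cut from C2 (C2') and from C8a (C8a') at once. It is the carbonyl carbon of 3,4-dimethoxybenzaldehyde, so 16 comes from the carbocycle-free bis-imide 11 by a twofold aldol/Friedel–Crafts [5+1] annulation that also brings in both pendant aryl rings.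
3. Enabling feature: C1 (C1') lies between an enolisable carbon (C2, alpha to the C2 carboxyl) and an arene carbon (C8a, para to the C6 oxygen), and it carries an aryl ring whose para oxygen stabilises a cation there. The two halves are mirror images, so opposite enantiomers of an oxazolidinone on the two C2 carboxyls programme them. The two C5–C5' atropisomers are then enantiomers, so the axis needs no control.
4. Compound 11 comes from one Stobbe half-ester 3, used twice: as the aryl bromide and, after borylation and loading of one auxiliary, as boronate 7. A Suzuki–Miyaura coupling forms C5–C5', and the mirror-image auxiliary is loaded afterwards.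
5. Ring order: the four benzene rings are bought and C5–C5' joins two of them. Ring A and, last, ring B are then closed in the same flask.

Key step: step 6

Assumption: the target structure leaves the C5–C5' axis undefined. Because the halves are mirror images, its two atropisomers are enantiomers, and the route aims at this one diastereomer without controlling the axis.

**Step 1**
Reactants: 1 2-bromo-3,4-dimethoxybenzaldehyde; 2 dimethyl succinate
Product: 3 (E)-4-(2-bromo-3,4-dimethoxyphenyl)-3-(methoxycarbonyl)but-3-enoic acid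
Conditions: NaOMe, MeOH, reflux; then 2 M HCl
Reagents that add atoms: none
Why: Stobbe condensation, in which the succinate enolate adds to the aldehyde, the alkoxide lactonises onto the distal ester and E1cB opening should give the half-ester with the aryl group cis to the CH2CO2H arm (E), the geometry the later ring closure needs.

**Step 2**
Reactants: 3 bromo half-ester
Product: 4 (E)-4-[3,4-dimethoxy-2-(4,4,5,5-tetramethyl-1,3,2-dioxaborolan-2-yl)phenyl]-3-(methoxycarbonyl)but-3-enoic acid
Conditions: B2pin2, Pd(dppf)Cl2, KOAc, 1,4-dioxane, 90 °C; then aq. citric acid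
Reagents that add atoms: bis(pinacolato)diboron, CC1(C)OB(OC1(C)C)B1OC(C)(C)C(C)(C)O1
Why: Miyaura borylation, run at the carboxylate stage so that the arylpalladium intermediate never sits next to an acidic imide CH2, should replace Br at the future C5' by the pinacol boronate without touching the E-alkene.

**Step 3**
Reactants: 4 boronate half-ester; 5 4-benzyl-1,3-oxazolidin-2-one, its enantiomer chosen for 2'R in 16
Product: 7 methyl (E)-4-(4-benzyl-2-oxo-1,3-oxazolidin-3-yl)-2-[3,4-dimethoxy-2-(pinacolboryl)benzylidene]-4-oxobutanoate, via mixed pivalic anhydride 6 (not isolated)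
Conditions: t-BuCOCl, Et3N, THF, −20 °C; then 5, LiCl, rt
Reagents that add atoms: pivaloyl chloride, CC(C)(C)C(=O)Cl (its acyl group stands in 6 only and is lost again)
Why: N-acylation of the oxazolidinone by a mixed anhydride under LiCl/Et3N activation needs no strong base, so the boronate and the beta,gamma-unsaturated acyl chain should survive; the stereocentre comes from 5.

**Step 4**
Reactants: 3 bromo half-ester; 7 imide boronate
Product: 8 biaryl acid imide: 2,2',3,3'-tetramethoxybiphenyl bearing at C6 the (E)-CH=C(CO2Me)CH2CO2H arm and at C6' the (E)-CH=C(CO2Me)CH2C(O)-(4-benzyl-2-oxooxazolidin-3-yl) arm (both atropisomers)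
Conditions: Pd(OAc)2, SPhos, K3PO4, toluene/H2O, 80 °C; then aq. citric acid
Reagents that add atoms: none
Why: Suzuki–Miyaura coupling with a bulky electron-rich biarylphosphine suited to hindered partners should form C5–C5', and the bromide partner reacts as its carboxylate so that no acidic imide CH2 can intercept the arylpalladium species by alpha-arylation.

**Step 5**
Reactants: 8 biaryl acid imide; 9 4-benzyl-1,3-oxazolidin-2-one, its enantiomer chosen for 2S in 16
Product: 11 unlike bis-imide: 2,2',3,3'-tetramethoxybiphenyl bearing at C6 and C6' the (E)-CH=C(CO2Me)CH2C(O)-(4-benzyl-2-oxooxazolidin-3-yl) arm with auxiliary 9 on one arm and its mirror image 5 on the other, via mixed pivalic anhydride 10 (not isolated)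
Conditions: t-BuCOCl, Et3N, THF, −20 °C; then 9, LiCl, rt
Reagents that add atoms: pivaloyl chloride, CC(C)(C)C(=O)Cl (its acyl group stands in 10 only and is lost again)
Why: The same mixed-anhydride N-acylation puts the mirror-image auxiliary on the second arm, so the two atropisomers of 8 should converge on the two enantiomers of one single diastereomer 11.

**Step 6**
Reactants: 11 unlike bis-imide; 12 3,4-dimethoxybenzaldehyde
Product: 16 dimethyl (1R,2S,1'S,2'R)-1,1'-bis(3,4-dimethoxyphenyl)-6,6',7,7'-tetramethoxy-2,2'-bis(4-benzyl-2-oxooxazolidine-3-carbonyl)-1,1',2,2'-tetrahydro-5,5'-binaphthalene-3,3'-dicarboxylate, via bis(boron enolate) 13 (not isolated), via bis(boron aldolate) 14 (not isolated), via ring-A-closed boron aldolate 15 (not isolated)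
Conditions: n-Bu2BOTf (2.4 equiv), i-Pr2NEt (2.8 equiv), CH2Cl2, −78 → 0 °C; 12 (3 equiv), −78 → 0 °C; then CF3CO2H, (CF3)2CHOH, 0 °C → rt
Reagents that add atoms: dibutylboron triflate, CCCCB(CCCC)OS(=O)(=O)C(F)(F)F (its Bu2B group stands in 13, 14 and 15 only and is lost again)
Why: Soft enolisation gives the bis[(Z)-boron enolate] 13, which adds twice to 12 through Zimmerman–Traxler chairs (Evans syn-aldol) to give 14; CF3CO2H then ionises each electron-rich benzylic C–O bond and the 3,4-dimethoxybenzyl cation is trapped by the neighbouring arene carbon (intramolecular Friedel–Crafts alkylation), first in one arm (15, drawn for ring A) and then in the other, so that the aldehyde carbon becomes C1 or C1' in a formal [5+1] annulation. The closest known reaction types are the alpha-selective boron aldol of beta,gamma-unsaturated N-acyl oxazolidinones and the acid-induced cyclodehydration of benzylic aldol adducts of benzylidenesuccinates and related butyrolactones to trans-1-aryl-1,2-dihydronaphthalenes, here telescoped and run in two directions. Ring A and then ring B each close by a six-membered cationic SEAr closure that forms C1–C8a (C1'–C8a'), endo with respect to the C4a=C8a arene bond and with the cationic carbon inside the new ring. C2 and C2' are set in the aldol by the auxiliary, the aldehyde reaching the enolate face remote from the benzyl group, so that the appropriate enantiomer of the auxiliary (9) should give 2S and its mirror image (5) 2'R, while C1 and C1' are set in the closure by C2 and C2', the planar cation being attacked anti to the bulky imide so that aryl and acyl groups end up trans (1R and 1'S); the carbinol centres of 14 are erased, so their purity does not matter. Site selectivity is secured because only C8a (C8a'), para to the C6 (C6') methoxy group, can reach the cation, the other ortho position being the biaryl carbon C5 (C5'), and because the methyl ester at C3 can add to the cation only reversibly. The step needs ring closure to outrun loss of H2 from the cation, which the non-basic, strongly ionising medium and the six-membered geometry held by the E-alkene should favour.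

**Step 7**
Reactants: 16 bis-cyclised bis-imide
Product: 18 (1R,2S,1'S,2'R)-1,1'-bis(3,4-dimethoxyphenyl)-6,6',7,7'-tetramethoxy-3,3'-bis(methoxycarbonyl)-1,1',2,2'-tetrahydro-5,5'-binaphthalene-2,2'-dicarboxylic acid, via bis(peroxy acid) 17 (not isolated)
Conditions: LiOH, H2O2, THF/H2O, 0 °C; Na2SO3; then 1 M HCl
Reagents that add atoms: hydrogen peroxide, OO
Why: Hydroperoxide attacks the exocyclic imide carbonyl selectively even in hindered N-acyl oxazolidinones, and at 0 °C the C2/C2' centres and the conjugated methyl esters should stay untouched while both auxiliaries are recovered.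

**Step 8**
Reactants: 18 diacid dimethyl ester
Product: 19 (1R,2S,1'S,2'R)-1,1'-bis(3,4-dimethoxyphenyl)-6,6',7,7'-tetramethoxy-1,1',2,2'-tetrahydro-5,5'-binaphthalene-2,2',3,3'-tetracarboxylic acid
Conditions: LiOH, THF/MeOH/H2O, 50 °C, N2; then 1 M HCl
Reagents that add atoms: lithium hydroxide, [Li+].[OH-]
Why: Saponification of the two conjugated methyl esters; the neighbouring C2 carboxylates make deprotonation at C2/C2' unlikely, the trans arrangement is in any case the more stable one, and exclusion of air guards against aromatisation.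

**Step 9**
Reactants: 19 tetraacid octamethyl ether
Product: 20 target, (1R,2S,1'S,2'R)-1,1'-bis(3,4-dihydroxyphenyl)-6,6',7,7'-tetrahydroxy-1,1',2,2'-tetrahydro-5,5'-binaphthalene-2,2',3,3'-tetracarboxylic acid
Conditions: BBr3 (20 equiv), CH2Cl2, −78 °C → rt; then H2O, 0 °C
Reagents that add atoms: none
Why: Lewis-acid ether cleavage (bromide attacks the methyl group of each boron-complexed aryl methyl ether) should free all eight phenols under acidic conditions, in which the dihydronaphthalene rings and their four stereocentres are not at risk.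

**Compound list**
1 | 2-bromo-3,4-dimethoxybenzaldehyde | O=Cc1ccc(OC)c(OC)c1Br | starting material
2 | dimethyl succinate | COC(=O)CCC(=O)OC | starting material
3 | (E)-4-(2-bromo-3,4-dimethoxyphenyl)-3-(methoxycarbonyl)but-3-enoic acid | OC(=O)C/C(C(=O)OC)=C\c1ccc(OC)c(OC)c1Br | intermediate
4 | (E)-4-[3,4-dimethoxy-2-(pinacolboryl)phenyl]-3-(methoxycarbonyl)but-3-enoic acid | OC(=O)C/C(C(=O)OC)=C\c1ccc(OC)c(OC)c1B1OC(C)(C)C(C)(C)O1 | intermediate
5 | 4-benzyl-1,3-oxazolidin-2-one (one enantiomer; 5 and 9 are drawn without their configuration, both free and in all derivatives except the by-products F8 and F9) | O=C1NC(Cc2ccccc2)CO1 | starting material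
6 | mixed pivalic anhydride of 4 | CC(C)(C)C(=O)OC(=O)C/C(C(=O)OC)=C\c1ccc(OC)c(OC)c1B1OC(C)(C)C(C)(C)O1 | intermediate
7 | imide boronate | O=C(C/C(C(=O)OC)=C\c1ccc(OC)c(OC)c1B1OC(C)(C)C(C)(C)O1)N1C(Cc2ccccc2)COC1=O | intermediate
8 | biaryl acid imide, auxiliary 5 on one arm | OC(=O)C/C(C(=O)OC)=C\c1ccc(OC)c(OC)c1-c1c(OC)c(OC)ccc1/C=C(C(=O)OC)\CC(=O)N1C(Cc2ccccc2)COC1=O | intermediate
9 | 4-benzyl-1,3-oxazolidin-2-one (mirror image of 5) | O=C1NC(Cc2ccccc2)CO1 | starting material
10 | mixed pivalic anhydride of 8 | CC(C)(C)C(=O)OC(=O)C/C(C(=O)OC)=C\c1ccc(OC)c(OC)c1-c1c(OC)c(OC)ccc1/C=C(C(=O)OC)\CC(=O)N1C(Cc2ccccc2)COC1=O | intermediate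
11 | unlike bis-imide, auxiliary 9 on one arm and its mirror image 5 on the other | O=C(C/C(C(=O)OC)=C\c1ccc(OC)c(OC)c1-c1c(OC)c(OC)ccc1/C=C(C(=O)OC)\CC(=O)N1C(Cc2ccccc2)COC1=O)N1C(Cc2ccccc2)COC1=O | intermediate
12 | 3,4-dimethoxybenzaldehyde | COc1ccc(C=O)cc1OC | starting material
13 | bis[(Z)-dibutylboron enolate] of 11 | CCCCB(CCCC)O/C(N1C(Cc2ccccc2)COC1=O)=C\C(C(=O)OC)=C/c1ccc(OC)c(OC)c1-c1c(OC)c(OC)ccc1/C=C(C(=O)OC)\C=C(/OB(CCCC)CCCC)N1C(Cc2ccccc2)COC1=O | intermediate
14 | bis(dibutylboron aldolate), syn in both arms: alpha and carbinol carbons (R,R) in the arm bearing 9, (S,S) in the arm bearing 5 | O=C([C@H](/C(C(=O)OC)=C\c1ccc(OC)c(OC)c1-c1c(OC)c(OC)ccc1/C=C(C(=O)OC)\[C@@H]([C@H](OB(CCCC)CCCC)c1ccc(OC)c(OC)c1)C(=O)N1C(Cc2ccccc2)COC1=O)[C@@H](OB(CCCC)CCCC)c1ccc(OC)c(OC)c1)N1C(Cc2ccccc2)COC1=O | intermediate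
15 | ring A closed (1R,2S), arm bearing 5 still the boron aldolate | COC(=O)C1=Cc2c(cc(OC)c(OC)c2-c2c(OC)c(OC)ccc2/C=C(C(=O)OC)\[C@@H]([C@H](OB(CCCC)CCCC)c2ccc(OC)c(OC)c2)C(=O)N2C(Cc3ccccc3)COC2=O)[C@@H](c2ccc(OC)c(OC)c2)[C@@H]1C(=O)N1C(Cc2ccccc2)COC1=O | intermediate
16 | bis-cyclised bis-imide (1R,2S,1'S,2'R) | COC(=O)C1=Cc2c(cc(OC)c(OC)c2-c2c(OC)c(OC)cc3c2C=C(C(=O)OC)[C@H](C(=O)N2C(Cc4ccccc4)COC2=O)[C@H]3c2ccc(OC)c(OC)c2)[C@@H](c2ccc(OC)c(OC)c2)[C@@H]1C(=O)N1C(Cc2ccccc2)COC1=O | intermediate
17 | bis(peroxy acid) at C2 and C2' | COC(=O)C1=Cc2c(cc(OC)c(OC)c2-c2c(OC)c(OC)cc3c2C=C(C(=O)OC)[C@H](C(=O)OO)[C@H]3c2ccc(OC)c(OC)c2)[C@@H](c2ccc(OC)c(OC)c2)[C@@H]1C(=O)OO | intermediate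
18 | 2,2'-diacid 3,3'-dimethyl ester octamethyl ether | COC(=O)C1=Cc2c(cc(OC)c(OC)c2-c2c(OC)c(OC)cc3c2C=C(C(=O)OC)[C@H](C(=O)O)[C@H]3c2ccc(OC)c(OC)c2)[C@@H](c2ccc(OC)c(OC)c2)[C@@H]1C(=O)O | intermediate
19 | tetraacid octamethyl ether | O=C(O)C1=Cc2c(cc(OC)c(OC)c2-c2c(OC)c(OC)cc3c2C=C(C(=O)O)[C@H](C(=O)O)[C@H]3c2ccc(OC)c(OC)c2)[C@@H](c2ccc(OC)c(OC)c2)[C@@H]1C(=O)O | intermediate
20 | CNP0242074.1 | O=C(O)C1=Cc2c(cc(O)c(O)c2-c2c(O)c(O)cc3c2C=C(C(=O)O)[C@H](C(=O)O)[C@H]3c2ccc(O)c(O)c2)[C@@H](c2ccc(O)c(O)c2)[C@@H]1C(=O)O | target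

**Step count**
Total step count: 9. Longest linear sequence: 9 steps (1 → 3 → 4 → 7 → 8 → 11 → 16 → 18 → 19 → 20, with 3 entering a second time in step 4).

**Steps most likely to fail**

Step 6. Proton loss from the benzylic cation (E1, giving the dibenzylidene diene) may outrun ring closure and erase the C2/C2' configuration, or the second annulation may stall. The fallback sets out from 11 and comes back at 16 and, through a second isomer, at 18.
- The boron aldol is run alone and 14 is worked up hydrolytically to the free bis-aldol F1.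
- MsCl/Et3N gives the bis-mesylate F2, which DBU eliminates in the same flask to the all-E bis(dibenzylidenesuccinic) imide F3.
- CF3SO3H in CH2Cl2 then effects the known protonative cyclisation of (E,E)-dibenzylidenesuccinates to trans-1-aryl-1,2-dihydronaphthalenes.
- The auxiliaries now serve only as resolving tags, and the trans,trans isomers are separated by chromatography.
- Both unlike isomers, 16 and the inverted unlike bis-imide F4, are taken through step 7, where both should give 18.

Step 4. Transmetalation and reductive elimination may be slow in a coupling that creates four ortho substituents. Competing processes are protodeboronation, base-induced migration of the benzylidene double bond and cleavage of the imide. The fallback sets out from 1 and comes back at 11.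
- Ullmann homocoupling of 1 (Cu powder, DMF, 150 °C) gives 5,5',6,6'-tetramethoxybiphenyl-2,2'-dicarbaldehyde F5.
- A twofold Stobbe condensation with 2 gives the bis(half-ester) F6.
- t-BuCOCl/Et3N gives the bis(mixed anhydride) F7, which acylates an equimolar mixture of 5 and 9 (LiCl).
- Compound 11 is separated by chromatography from the like (R,R)-bis-imide F8 and the like (S,S)-bis-imide F9.
- F8 and F9 are cleaved back to F6 with LiOH/H2O2 and recycled.

Step 9. Ether cleavage may stay incomplete because boron chelates of the poorly soluble tetraacid precipitate, and the four catechols may oxidise during work-up. The fallback sets out from 18 and comes back at 20, with the order of the endgame inverted.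
- BBr3 is applied to the more soluble ester 18 to give the octaphenol dimethyl ester F10.
- The two methyl esters are hydrolysed last (LiOH, Na2S2O4, degassed THF/H2O, argon; then HCl).

**Further compounds**
F1 | step 6 | free bis-aldol | O=C([C@H](/C(C(=O)OC)=C\c1ccc(OC)c(OC)c1-c1c(OC)c(OC)ccc1/C=C(C(=O)OC)\[C@@H]([C@H](O)c1ccc(OC)c(OC)c1)C(=O)N1C(Cc2ccccc2)COC1=O)[C@@H](O)c1ccc(OC)c(OC)c1)N1C(Cc2ccccc2)COC1=O
F2 | step 6 | bis-mesylate | O=C([C@H](/C(C(=O)OC)=C\c1ccc(OC)c(OC)c1-c1c(OC)c(OC)ccc1/C=C(C(=O)OC)\[C@@H]([C@H](OS(C)(=O)=O)c1ccc(OC)c(OC)c1)C(=O)N1C(Cc2ccccc2)COC1=O)[C@@H](OS(C)(=O)=O)c1ccc(OC)c(OC)c1)N1C(Cc2ccccc2)COC1=O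
F3 | step 6 | all-E bis(dibenzylidenesuccinic) imide | O=C(N1C(Cc2ccccc2)COC1=O)C(=C/c1ccc(OC)c(OC)c1)/C(C(=O)OC)=C\c1ccc(OC)c(OC)c1-c1c(OC)c(OC)ccc1/C=C(C(=O)OC)\C(=C/c1ccc(OC)c(OC)c1)C(=O)N1C(Cc2ccccc2)COC1=O
F4 | step 6 | inverted unlike bis-imide, the diastereomer of 16 with the two auxiliaries exchanged: (1S,2R) half on auxiliary 9 and (1R,2S) half on auxiliary 5 | COC(=O)C1=Cc2c(cc(OC)c(OC)c2-c2c(OC)c(OC)cc3c2C=C(C(=O)OC)[C@H](C(=O)N2C(Cc4ccccc4)COC2=O)[C@H]3c2ccc(OC)c(OC)c2)[C@@H](c2ccc(OC)c(OC)c2)[C@@H]1C(=O)N1C(Cc2ccccc2)COC1=O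
F5 | step 4 | 5,5',6,6'-tetramethoxybiphenyl-2,2'-dicarbaldehyde | O=Cc1ccc(OC)c(OC)c1-c1c(OC)c(OC)ccc1C=O
F6 | step 4 | bis(half-ester) | OC(=O)C/C(C(=O)OC)=C\c1ccc(OC)c(OC)c1-c1c(OC)c(OC)ccc1/C=C(C(=O)OC)\CC(=O)O
F7 | step 4 | bis(mixed anhydride) | CC(C)(C)C(=O)OC(=O)C/C(C(=O)OC)=C\c1ccc(OC)c(OC)c1-c1c(OC)c(OC)ccc1/C=C(C(=O)OC)\CC(=O)OC(=O)C(C)(C)C
F8 | step 4 | like (R,R)-bis-imide | O=C(C/C(C(=O)OC)=C\c1ccc(OC)c(OC)c1-c1c(OC)c(OC)ccc1/C=C(C(=O)OC)\CC(=O)N1[C@H](Cc2ccccc2)COC1=O)N1[C@H](Cc2ccccc2)COC1=O
F9 | step 4 | like (S,S)-bis-imide | O=C(C/C(C(=O)OC)=C\c1ccc(OC)c(OC)c1-c1c(OC)c(OC)ccc1/C=C(C(=O)OC)\CC(=O)N1[C@@H](Cc2ccccc2)COC1=O)N1[C@@H](Cc2ccccc2)COC1=O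
F10 | step 9 | octaphenol dimethyl ester | COC(=O)C1=Cc2c(cc(O)c(O)c2-c2c(O)c(O)cc3c2C=C(C(=O)OC)[C@H](C(=O)O)[C@H]3c2ccc(O)c(O)c2)[C@@H](c2ccc(O)c(O)c2)[C@@H]1C(=O)O
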